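- When I read your note asking for a quick number, I had the two earlier runs beside it, and this is what stood on the bench:

| flask | substrate | partner | catalyst | remark | time |
|---|---|---|---|---|---|
| Friday's | 0.30 M | 0.75 M | 1.9 mM (in portions, 4) | run made earlier; portions every 30 s |  |
| Saturday's | 0.30 M | 3 M | 1.9 mM (in portions, 4) | run made earlier; portions every 30 s |  |
| flask | 0.30 M | 1.50 M | 1.9 mM (in portions, 4) | the portions of catalyst follow each other after 30 s, the first at the start | 2.0 min |

| run | time / s | substrate / % | target / % | side product / % |
|---|---|---|---|---|
| Friday's | 10.0 | 95.6 | 4.4 | 0.6 |
| Friday's | 25.0 | 90.1 | 6.0 | 3.2 |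
| Friday's | 40.0 | 83.8 | 9.2 | 8.1 |
| Friday's | 60.0 | 75.1 | 10.9 | 13.4 |
| Friday's | 90.0 | 63.9 | 12.4 | 24.6 |
| Saturday's | 10.0 | 85.4 | 12.4 | 2.4 |
| Saturday's | 25.0 | 68.6 | 21.4 | 10.2 |
| Saturday's | 40.0 | 51.2 | 29.5 | 20.2 |
| Saturday's | 60.0 | 37.9 | 30.7 | 30.0 |
| Saturday's | 90.0 | 28.9 | 28.3 | 42.6 |

(readings scatter by 0.5 percentage points)

* why nothing more happens at 2.0 min, or that something still does (all of the substrate has reacted / forward and back rates have come level / it is still moving / the partner has run out first)
* part of the substrate gone at 2.0 min
* the target standing at 2.0 min, as a percentage of the substrate charged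
* the side product standing at 2.0 min, as a percentage of the substrate charged

- percent here means substrate units held: one side product counts as two
- the reaction counts as stopped when no species that holds the substrate changes by six tenths of a point or more over the second half of the time

- I went to logarithms and carried one quantity, the standing quotient Q = [target]/([substrate][partner]), a reaction quotient. Taking logarithms gave log([target]/[substrate]) = log Q + log [partner], so the partner's effect became a simple addition.
- I took each target to have used one partner, and each side product, counted as two, to hold one partner as well, so I reckoned the partner left at 90.0 s: 0.676 M in Friday's run and 2.85 M in Saturday's.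
- Those readings gave Q of 0.287 M⁻¹ on Friday and 0.343 M⁻¹ on Saturday.
- For the new flask, with [partner] at 1.50 M, I therefore put log([target]/[substrate]) between −0.366 and −0.289, a ratio of 0.430 to 0.515.
- Side product had risen 11 percentage points and 13 points over the last intervals of those runs, so I expected the new flask to be still moving.
- Your forecast said: it is still moving, with 59 % gone, target 17 % and side product 42 %, since “Side product still climbs well over” the margin. Its ratio of 0.415 lay slightly below my range.
- The flask gave: it is still moving, with 61.5 % gone, target 17.2 % and side product 44.4 %.

    substrate + target → side product (k = 0.0680 M⁻¹ s⁻¹)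
    substrate + partner + catalyst ⇌ target + catalyst, rate k2*[substrate]*[partner]*[catalyst] forward; the back reaction follows from the equilibrium constant (K = 0.340 M⁻¹, k = 11.0 M⁻² s⁻¹)

- The flask's Q was 0.323 M⁻¹, between the two readings. The neighbour with 4.7 × 10⁻⁴ M of catalyst reached a Q of 0.186 M⁻¹, and its side product of 30.2 % lay under the forecast's 42 %, so at that catalyst charge the forecast's number did not hold. The flask was still moving at 2.0 min because the time given was short: its side product stood at 44.4 % then, and the same flask left until 20.0 min reached 91.1 %.

All runs come from a simulation for substances that don't exist; scatter was added.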